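The target is read as a citral-type C10 chain holding two units of one hydroxyquinolone. Ring B (O4'', C4'', C3'', C5, C6, C1) is cut at its tertiary ether bond O4''–C1, and rings A and C are cut together by a retro hetero-Diels–Alder step. In one flask an acyclic enal with a masked quinolone at C5 condenses with the second quinolone. The oxatriene closes rings C and A by intramolecular [4+2]. Acid then frees the enol at C5, which traps the C1 cation and closes ring B last. Exploited: the 1,3-diaxial fit of C5–C3'' and C1–O4'' across ring C, and allylic strain at C5.

Key step: step 5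

Atom labels (kept for the same atoms in every compound):
- Ring C is C1 (bears CH3 and O4'')–C2H2–C3H–C4H–C5H–C6H2. C8 is the C(CH3)2 carbon on C4.
- Primed atoms (C2', C3', C4', O4') belong to the quinolone joined through ring A (O4', C4', C3', C3, C4, C8).
- Double-primed atoms belong to the quinolone joined through ring B.
- In these labels the target is 1S,3R,4R,5R. Ring A is cis-fused at C3/C4, C3'' on C5 is trans to C8, and O4'' on C1 lies on the same face as C3''.

Assumption: the (R,R)-diamine is taken to give the R adduct, as in the analogous addition of 4-hydroxycoumarin to benzylideneacetone. The (S,S)-diamine is sold as well and is used if the sense proves opposite.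

Step 1
Reactants: 1 4-hydroxy-1-methylquinolin-2(1H)-one; 2 (3E)-6-methylhepta-3,5-dien-2-one
Product: 3 4-hydroxy-1-methyl-3-[(4R)-6-methyl-2-oxohept-5-en-4-yl]quinolin-2(1H)-one (open keto-enol tautomer drawn; the new centre is C5)
Conditions: (R,R)-1,2-diphenylethane-1,2-diamine (10 mol%), AcOH, THF, 25 °C; recrystallisation
Reagents that add atoms: none
Why: Iminium-catalysed enantioselective Michael addition of the warfarin type, in which the primary amine activates the ketone of 2, the gem-dimethyl terminus blocks the 1,6-mode so that C3'' attacks the β-carbon (C5), and the chiral diamine shields one face of the iminium ion and so sets C5 as R.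

Step 2
Reactants: 3 4-hydroxy-1-methyl-3-[(4R)-6-methyl-2-oxohept-5-en-4-yl]quinolin-2(1H)-one
Product: 4 4-(methoxymethoxy)-1-methyl-3-[(4R)-6-methyl-2-oxohept-5-en-4-yl]quinolin-2(1H)-one
Conditions: MOMCl, i-Pr2NEt, CH2Cl2, 0 to 25 °C
Reagents that add atoms: chloromethyl methyl ether (MOMCl), COCCl
Why: O-alkylation of the acidic enol by a hard electrophile (Williamson-type ether synthesis) drains the ring-chain tautomerism of 3, keeps O4'' silent until the last operation and shuts the retro-Michael channel, so C5 is untouched.

Step 3
Reactants: 4 4-(methoxymethoxy)-1-methyl-3-[(4R)-6-methyl-2-oxohept-5-en-4-yl]quinolin-2(1H)-one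
Product: 5 (5R)-5-[4-(methoxymethoxy)-1-methyl-2-oxo-1,2-dihydroquinolin-3-yl]-3,7-dimethylocta-2,6-dienenitrile (2E isomer drawn; the 2Z isomer is expected beside it and is carried on)
Conditions: (EtO)2P(O)CH2CN, NaH, THF, 0 to 25 °C
Reagents that add atoms: diethyl cyanomethylphosphonate, N#CCP(=O)(OCC)OCC
Why: Horner–Wadsworth–Emmons olefination with the small cyanomethylphosphonate anion is reliable on methyl ketones, adds C2 and C3 to C1 in one operation, and its E/Z outcome is irrelevant because this alkene is equilibrated in step 5, while C5 carries no acidic hydrogen.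

Step 4
Reactants: 5 (5R)-5-[4-(methoxymethoxy)-1-methyl-2-oxo-1,2-dihydroquinolin-3-yl]-3,7-dimethylocta-2,6-dienenitrile
Product: 7 (5R)-5-[4-(methoxymethoxy)-1-methyl-2-oxo-1,2-dihydroquinolin-3-yl]-3,7-dimethylocta-2,6-dienal (2E drawn; 2Z beside it), via N-aluminated aldimine 6 (not isolated)
Conditions: i-Bu2AlH, toluene, −78 °C; then H2O, 0 to 25 °C, filtration through Celite
Reagents that add atoms: water, O
Why: Partial reduction of a conjugated nitrile with i-Bu2AlH stops at the N-aluminated aldimine 6, which water hydrolyses to the enal, while the lactam carbonyl, the acetal and both alkenes are inert at −78 °C and C5 is not touched.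

Step 5
Reactants: 7 (5R)-5-[4-(methoxymethoxy)-1-methyl-2-oxo-1,2-dihydroquinolin-3-yl]-3,7-dimethylocta-2,6-dienal; 1 4-hydroxy-1-methylquinolin-2(1H)-one
Product: 11 target (1S,3R,4R,5R)-bis(pyranoquinolinone) CNP0229685.6, via 1-oxatriene 8 (not isolated), via MOM-protected cycloadduct 9 (not isolated), via free enol 10 (not isolated)
Conditions: ethylenediammonium diacetate (20 mol%), xylenes, 140 °C; then cool, TsOH·H2O (cat., in excess over the diamine), 60 °C, same flask
Reagents that add atoms: none
Why: Amine-catalysed Knoevenagel condensation joins C3' of 1 to the aldehyde carbon C3 of 7 and gives 1-oxatriene 8, whose alkene isomers interconvert through iminium exchange and reversible oxa-6π electrocyclisation; the isomer with the Z C1=C2 bond lets the heterodiene O4'=C4'–C3'=C3 add across the tethered C4=C8 alkene in an inverse-electron-demand intramolecular hetero-Diels–Alder reaction (9), after which TsOH hydrolyses the acetal (10), protonates C2 and lets O4'' trap the tertiary C1 cation (11). The closest known reaction types are the domino Knoevenagel/hetero-Diels–Alder reaction of 4-hydroxyquinolin-2-ones with prenyl-tethered aldehydes, the cyclisation of citral-derived oxatrienes to cis-fused tetrahydrocannabinol-type pyrans, and the acid closure of cannabidiol-type phenols onto the ring alkene that gives 2-oxabicyclo[3.3.1]nonanes. Rings C and A close together in the fused mode of the [4+2] event (bonds C3–C4 and O4'–C8), and ring B closes last by 6-exo-trig Markovnikov hydroalkoxylation (bond O4''–C1). C3 and C4 are controlled by the sp2-rich tether, which allows only the endo, cis-fusing approach, and by A(1,3) strain at C5, which puts H5 in the plane of the C4=C8 bond next to its Z methyl group so that the heterodiene arrives on the tether face, anti to the bulky quinolone, and C8 ends trans to C3''; C1 is controlled by the bridge, since O4'' can reach only the face of ring C on which the axial C5–C3'' bond stands. The step needs the [4+2] path to win over the 6π valence isomer, which the reversibility of the latter and the irreversibility of the former at 140 °C should secure, the ketone C4'=O and not the lactam C2'=O to act as heterodiene, which its lower-lying acceptor orbital favours, and O4'' to stay silent until rings A and C exist, which the MOM group secures. The acid stage needs ring A to survive, which catalytic sulfonic acid at moderate temperature should allow because ionising a formed tertiary ether costs more than protonating the trisubstituted alkene.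

Compound list

1 | 4-hydroxy-1-methylquinolin-2(1H)-one | Cn1c(=O)cc(O)c2ccccc21 | starting material
2 | (3E)-6-methylhepta-3,5-dien-2-one | CC(=O)/C=C/C=C(C)C | starting material
3 | 4-hydroxy-1-methyl-3-[(4R)-6-methyl-2-oxohept-5-en-4-yl]quinolin-2(1H)-one | CC(=O)C[C@H](C=C(C)C)c1c(O)c2ccccc2n(C)c1=O | intermediate
4 | 4-(methoxymethoxy)-1-methyl-3-[(4R)-6-methyl-2-oxohept-5-en-4-yl]quinolin-2(1H)-one | CC(=O)C[C@H](C=C(C)C)c1c(OCOC)c2ccccc2n(C)c1=O | intermediate
5 | (5R)-5-[4-(methoxymethoxy)-1-methyl-2-oxo-1,2-dihydroquinolin-3-yl]-3,7-dimethylocta-2,6-dienenitrile (2E drawn) | N#C/C=C(\C)C[C@H](C=C(C)C)c1c(OCOC)c2ccccc2n(C)c1=O | intermediate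
6 | N-(diisobutylaluminio) aldimine of enal 7 (5R; 2E drawn; not isolated) | CC(C)C[Al](CC(C)C)N=C/C=C(\C)C[C@H](C=C(C)C)c1c(OCOC)c2ccccc2n(C)c1=O | intermediate
7 | (5R)-5-[4-(methoxymethoxy)-1-methyl-2-oxo-1,2-dihydroquinolin-3-yl]-3,7-dimethylocta-2,6-dienal (2E drawn) | O=C/C=C(\C)C[C@H](C=C(C)C)c1c(OCOC)c2ccccc2n(C)c1=O | intermediate
8 | 1-oxatriene: 1-methyl-3-dienylidenequinoline-2,4-dione from 7 and 1 (C5 R; both alkene geometries mobile and left open; not isolated) | CN1C(=O)C(=CC=C(C)C[C@H](C=C(C)C)c2c(OCOC)c3ccccc3n(C)c2=O)C(=O)c2ccccc21 | intermediate
9 | MOM-protected cycloadduct (3R,4S,5R): ring A cis-fused to cyclohexene ring C (C1=C2), C5 carries the 4-(methoxymethoxy)quinolone trans to C8 (not isolated) | Cn1c(=O)c2c(c3ccccc31)OC(C)(C)[C@@H]1[C@H]2C=C(C)C[C@H]1c1c(OCOC)c2ccccc2n(C)c1=O | intermediate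
10 | free enol (3R,4S,5R): as 9 with O4''–H (not isolated) | Cn1c(=O)c2c(c3ccccc31)OC(C)(C)[C@@H]1[C@H]2C=C(C)C[C@H]1c1c(O)c2ccccc2n(C)c1=O | intermediate
11 | CNP0229685.6, (1S,3R,4R,5R) in the labels above: ring A cis-fused at C3/C4, ring B bridging C5 and C1 on the face opposite to C8 | Cn1c(=O)c2c(c3ccccc31)OC(C)(C)[C@@H]1[C@H]2C[C@]2(C)C[C@H]1c1c(c3ccccc3n(C)c1=O)O2 | target

Total step count: 5. Longest linear sequence: 5 (steps 1 to 5; compound 1 enters twice).

Steps most likely to fail

1. Step 5.
- What may go wrong: the oxatriene may rest in its oxa-6π valence isomer and enter the [4+2] channel too slowly. In the acid stage ring A may ionise at its tertiary ether and reclose in the trans sense.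
- Fallback: the flask operation is split, and the proton-driven closure is replaced by a radical-polar crossover. It sets out from 9, this time isolated after the thermal stage is run alone in a sealed tube.
- Dilute aqueous HCl in THF at 25 °C removes the acetal and gives enol 10, also isolated.
- Enol 10 is closed by Mukaiyama-type hydrogen-atom-transfer hydroalkoxylation. The reagents are [N,N'-bis(3,5-di-tert-butylsalicylidene)-1,2-cyclohexanediaminato]cobalt (C36H52CoN2O2, a complex of divalent cobalt), N-fluoro-2,4,6-trimethylpyridinium triflate and PhSiH3 in toluene at 25 °C.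
- Hydrogen is delivered to C2, the tertiary C1 radical is oxidised to the cation level, and O4'' captures it. No free acid is present, so ring A should stay closed.
- The fallback comes back to the route at 11 and makes no compound outside the list (F0).

2. Step 1.
- What may go wrong: poor facial selectivity on the slim isobutenyl-substituted iminium ion, leakage into the 1,6-mode, or erosion of the new centre by retro-Michael exchange during the long reaction time.
- Fallback: classical resolution replaces asymmetric catalysis. It sets out from 1 and 2.
- Uncatalysed base-promoted addition (Et3N, MeOH, reflux) gives the racemic adduct F1.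
- Because the enol is as acidic as that of warfarin, F1 is paired with 1-phenylethylamine (one antipode) in EtOH. Fractional crystallisation should deliver the salt of the R acid F2, while the more soluble salt of the S acid F3 stays in the mother liquor. The amine antipode that furnishes the less soluble salt with the R acid is the one used.
- Partition of F2 between 1 M HCl and EtOAc brings the fallback back to the route at 3.

3. Step 3.
- What may go wrong: enolisation of the methyl ketone by the phosphonate anion in place of addition, so that the olefination stalls.
- Fallback: the two carbons are added as an alkyne and the oxygen is transposed. It sets out from 4.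
- HC≡CMgBr with LaCl3·2LiCl in THF at 0 °C gives the tertiary propargylic alcohol F4. Both C1 epimers form, and this centre is lost in the next operation.
- Meyer–Schuster rearrangement follows, through the vanadate ester with VO(OSiPh3)3 (pentavalent vanadium) in xylenes at 140 °C, as used for dehydrolinalool-type substrates. An oxo-metal catalyst is chosen over a carbophilic one because the 1,6-enyne array would otherwise cycloisomerise.
- This gives the enal directly, and the fallback comes back to the route at 7, bypassing 5 and 6.

Further compounds

F0 | step 5 | none | none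
F1 | step 1 | racemic 4-hydroxy-1-methyl-3-(6-methyl-2-oxohept-5-en-4-yl)quinolin-2(1H)-one | CC(=O)CC(C=C(C)C)c1c(O)c2ccccc2n(C)c1=O
F2 | step 1 | 1-phenylethylammonium salt of 3 (R acid; the SMILES of F2 and F3 omit the configuration of the amine) | CC(=O)C[C@H](C=C(C)C)c1c([O-])c2ccccc2n(C)c1=O.CC([NH3+])c1ccccc1
F3 | step 1 | 1-phenylethylammonium salt of the enantiomer of 3 (S acid) | CC(=O)C[C@@H](C=C(C)C)c1c([O-])c2ccccc2n(C)c1=O.CC([NH3+])c1ccccc1
F4 | step 3 | 3-[(4R)-6-hydroxy-2,6-dimethyloct-2-en-7-yn-4-yl]-4-(methoxymethoxy)-1-methylquinolin-2(1H)-one (both carbinol epimers) | C#CC(C)(O)C[C@H](C=C(C)C)c1c(OCOC)c2ccccc2n(C)c1=O
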